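**Plan**

1. Numbering used throughout: furanone = O, C1 (enol-ether C), C2, C3 (C=O), C4 (bears CH3 = C15); exocyclic C5; butenolide = O, C6, C7, C11 (bears CH2OAc = C13), C12; chain C8 (ester carbon), C9, C10 (bears CH3 = C14).
2. Cuts: the C8 ester C–O; the butenolide is traced back to a furan (C12–H, C5 as CH2 on C6); then C4–C5, which opens the nine-membered ring (C4, C5, C6, C7, C8, C9, C10, C1, O); then O–C1 and C2–C3 of the furanone, C10–C1, C8–C9 and C5–C6.
3. Enabling feature: C3=O/C4 is the keto form of a 2-methyl-3-hydroxyfuran, so C4 is the carbon terminus of an aromatic 3-furanolate; C5 sits on C6 of a ring that can be carried as a furan, so an oxygenated C5 is a furfuryl (η3-benzyl type) electrophile. Helpers: butenolide held as furan, C8 held as ketone (no alkoxide competitor), C5–O as tert-butyl carbonate (leaving group and internal base).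
4. Forward: furan first, chain built on it, furanone closed by Au catalysis, nine-membered ring closed last by Pd-catalysed dearomatising C-furfurylation of the furanolate; then ketone reduction, esterification, furan → (E)-alkylidene butenolide.
5. Stereochemistry: C10 from Rh-catalysed asymmetric conjugate alkynylation; C4 in the ring closure (ligand control); C8 from CBS reduction of the ring ketone; the C5=C6 geometry is dictated by the ring.

Key step: step 13

Assumption: the ligand antipode written in step 6 ((R)-DTBM-SEGPHOS) is the one expected to give 10S; the sense of induction is to be confirmed on the first run, and the mirror-image ligand is used with nothing else changed if it is reversed. For step 13, the DACH-phenyl enantiomer that delivers 4S is chosen from the sense of induction found on the first run.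

**Step 1**
Reactants: 1 furan-3,4-diyldimethanol
Product: 2 mono-TBS ether of 1
Conditions: NaH (1.0 equiv), THF, 0 °C; TBSCl (1.0 equiv), rt
Reagents that add atoms: tert-butyldimethylsilyl chloride, CC(C)(C)[Si](C)(C)Cl
Why: Monosilylation of a symmetric diol through its sparingly soluble mono-sodium alkoxide (O-silylation) should stop at one silyl ether, which becomes the C13 oxygen.

**Step 2**
Reactants: 2 mono-TBS ether
Product: 3 4-(TBS-oxymethyl)furan-3-carbaldehyde
Conditions: MnO2 (excess), CH2Cl2, rt
Reagents that add atoms: none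
Why: MnO2 oxidises the furylmethanol (benzylic-type alcohol) to the aldehyde (future C8) and leaves furan and silyl ether alone.

**Step 3**
Reactants: 3 furan aldehyde
Product: 6 racemic C5,C8-diol, via lithium alkoxide 4 (not isolated), via C6-lithio alkoxide 5 (not isolated)
Conditions: (E)-1-bromoprop-1-ene, t-BuLi (2 equiv), Et2O, –78 °C, then 3; n-BuLi (1.3 equiv), TMEDA, –78 to 0 °C; (CH2O)n, –78 °C to rt; H2O
Reagents that add atoms: (E)-1-bromoprop-1-ene, C/C=C/Br; formaldehyde (as paraformaldehyde), C=O
Why: 1,2-Addition of (E)-prop-1-enyllithium (Br/Li exchange with retention) gives an alkoxide that directs ortho-lithiation (directed metalation, complex-induced proximity) to the adjacent furan α-carbon C6 rather than C12, and formaldehyde traps the aryllithium to install C5; the C8 carbinol is racemic and is oxidised in step 5.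

**Step 4**
Reactants: 6 diol
Product: 7 primary tert-butyl carbonate
Conditions: Boc2O (1.1 equiv), N-methylimidazole (cat.), Et3N, CH2Cl2, –20 °C
Reagents that add atoms: di-tert-butyl dicarbonate, CC(C)(C)OC(=O)OC(=O)OC(C)(C)C
Why: Chemoselective O-acylation of the unhindered primary furfuryl alcohol over the flanked secondary carbinol installs the later leaving group at C5.

**Step 5**
Reactants: 7 hydroxy carbonate
Product: 8 (E)-enone
Conditions: MnO2 (excess), CH2Cl2, rt
Reagents that add atoms: none
Why: MnO2 oxidation of the allylic and furylic secondary alcohol gives the enone and removes the racemic centre; carbonate and silyl ether are inert.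

**Step 6**
Reactants: 8 enone
Product: 9 (10S) β-alkynyl ketone
Conditions: [Rh(OAc)(C2H4)2]2 (2.5 mol %), (R)-DTBM-SEGPHOS (6 mol %), (triisopropylsilyl)acetylene (2 equiv), 1,4-dioxane, 80 °C
Reagents that add atoms: (triisopropylsilyl)acetylene, C#C[Si](C(C)C)(C(C)C)C(C)C
Why: Rh(I)/bisphosphine-catalysed asymmetric conjugate alkynylation of the (E)-enone (the bulky silyl group suppresses alkyne dimerisation) forms C10–C1 and sets C10 by ligand-controlled face selection.

**Step 7**
Reactants: 9 silylated alkynyl ketone
Product: 10 terminal alkyne with free C13–OH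
Conditions: TBAF (2.5 equiv), AcOH (2.5 equiv), THF, 0 °C to rt
Reagents that add atoms: none
Why: Fluoride-mediated desilylation cleaves the C(sp)–Si bond and the primary silyl ether in one operation, and the acetic acid buffer should spare the tert-butyl carbonate and C10.

**Step 8**
Reactants: 10 hydroxy alkyne
Product: 11 C13 acetate
Conditions: Ac2O, pyridine, DMAP (cat.), CH2Cl2, 0 °C
Reagents that add atoms: acetic anhydride, CC(=O)OC(C)=O
Why: Standard acetylation of the only free hydroxyl puts the C13 acetate of the target in place before any base-sensitive ring exists.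

**Step 9**
Reactants: 12 (S)-lactic acid
Product: 13 bis-triethylsilyl derivative
Conditions: TESCl (2.2 equiv), imidazole, CH2Cl2, 0 °C to rt
Reagents that add atoms: chlorotriethylsilane, CC[Si](Cl)(CC)CC
Why: Silylation of both hydroxyl and carboxyl groups gives the silyl ester needed for neutral acid chloride formation.

**Step 10**
Reactants: 13 silyl ester
Product: 14 (S)-2-(triethylsilyloxy)propanoyl chloride
Conditions: (COCl)2, DMF (cat.), CH2Cl2, 0 °C to rt
Reagents that add atoms: oxalyl chloride, ClC(=O)C(Cl)=O
Why: Silyl esters are converted into acid chlorides by oxalyl chloride/DMF under neutral conditions (Vilsmeier-type activation), so the silyl ether survives.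

**Step 11**
Reactants: 11 terminal alkyne; 14 acid chloride
Product: 15 alkynone
Conditions: 14 (1.3 equiv), CuI (5 mol %), Et3N (1.5 equiv), THF, rt
Reagents that add atoms: none
Why: Cu(I)-catalysed acylation of the terminal alkyne (acyl Sonogashira-type coupling run without Pd so that the furfuryl carbonate is not ionised) forms C2–C3.

**Step 12**
Reactants: 15 silyloxy alkynone
Product: 17 3(2H)-furanone, via hydroxy alkynone 16 (not isolated)
Conditions: HF·pyridine, THF, 0 °C; crude product, then Ph3PAuNTf2 (2 mol %), toluene, rt
Reagents that add atoms: none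
Why: After removal of the labile α-keto silyl ether, cationic Au(I) activates the ynone for 5-endo-dig attack of the γ-hydroxyl (cycloisomerisation of a γ-hydroxy alkynone) to form O–C1; the C4–H centre made here is erased in step 13.

**Step 13**
Reactants: 17 furanone furfuryl carbonate
Product: 18 nine-membered-ring ketone (4S,10S)
Conditions: Pd2(dba)3·CHCl3 (5 mol %), trans-DACH-phenyl bis(2-diphenylphosphinobenzamide) ligand (12 mol %, the appropriate enantiomer for 4S), toluene, 50 °C, 17 added by syringe pump (final 1 mM)
Reagents that add atoms: none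
Why: Proposed new method: Pd(0) ionises the C5–O tert-butyl carbonate to a cationic η3-furfuryl-Pd complex, the tert-butoxide released with CO2 deprotonates C4–H to the aromatic 3-furanolate, and outer-sphere attack of C4 on the exocyclic CH2 terminus forms C4–C5, which dearomatises the furanolate to the 2,2-disubstituted furanone and returns the aromatic furan and Pd(0). The closest known reaction type is the Pd-catalysed enantioselective benzylation (Tsuji–Trost type) of aromatic enolates such as azlactone and oxindole enolates with (hetero)arylmethyl carbonates, here run intramolecularly on a 3(2H)-furanone enolate. The nine-membered ring (C4, C5, C6, C7, C8, C9, C10, C1, O) closes in a formal 9-exo-tet mode at C5 (leaving group outside the ring), helped by two planar five-membered rings and the sp2 C8, while high dilution suppresses dimerisation. C4 is the only new stereocentre and the 4S face is to be imposed by the chiral pocket of the ligand, because the resident C10 centre should bias only weakly (its methyl lies in the furanolate plane in one transition state and perpendicular to it in the other). The step needs C- over O-alkylation and C4 over C2 attack, expected from the soft outer-sphere mechanism and from C4 being flanked by ring O and O–; it also needs ionisation at C5 and not C13, secured by the carbonate on the 2-furylmethyl carbon against the poorer acetate on the 3-furylmethyl carbon, and the ketone at C8 leaves no alkoxide that could capture the η3 terminus.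

**Step 14**
Reactants: 18 ring ketone
Product: 19 ring alcohol (4S,8S,10S)
Conditions: (R)-2-methyl-CBS-oxazaborolidine (1.0 equiv), BH3·SMe2 (1.2 equiv), THF, –30 °C; aqueous work-up
Reagents that add atoms: none
Why: CBS reduction should take the furyl ketone in preference to the vinylogous-ester carbonyl C3 and the acetate, and the (R)-oxazaborolidine delivers hydride to the face that gives 8S (furyl as large group).

**Step 15**
Reactants: 20 ethyl 2-(hydroxymethyl)prop-2-enoate
Product: 21 TBS ether
Conditions: TBSCl, imidazole, CH2Cl2, rt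
Reagents that add atoms: tert-butyldimethylsilyl chloride, CC(C)(C)[Si](C)(C)Cl
Why: Routine O-silylation protects the primary allylic alcohol of the side chain.

**Step 16**
Reactants: 21 silyl ether ester
Product: 22 2-(TBS-oxymethyl)prop-2-enoic acid
Conditions: LiOH, THF/H2O, 0 °C; 1 M HCl to pH 3
Reagents that add atoms: lithium hydroxide, [Li+].[OH-]
Why: Saponification of the ethyl ester gives the acid while the silyl ether survives cold hydroxide.

**Step 17**
Reactants: 19 ring alcohol; 22 acid
Product: 23 C8 ester
Conditions: 22 (1.5 equiv), DCC, DMAP (cat.), CH2Cl2, 0 °C to rt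
Reagents that add atoms: none
Why: Steglich esterification acylates the only free hydroxyl with retention at C8.

**Step 18**
Reactants: 23 furan ester
Product: 26 O-TBS target, via furan endoperoxide 24 (not isolated), via hydroxybutenolide 25 (not isolated)
Conditions: O2, hν (visible), rose bengal (cat.), i-Pr2NEt, CH2Cl2, –78 °C; then Ac2O, Et3N, DMAP (cat.), 0 °C to rt
Reagents that add atoms: dioxygen, O=O
Why: [4+2] Addition of singlet oxygen to the electron-rich trisubstituted furan, Kornblum–DeLaMare fragmentation at the only bridgehead hydrogen (C12–H) and acylative dehydration of the C6 hemiketal should give the butenolide with C12=O and the C5=C6 bond, whose E geometry (C4 cis to C7) is enforced by the nine-membered ring.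

**Step 19**
Reactants: 26 O-TBS target
Product: 27 target
Conditions: HF·pyridine, THF/pyridine, 0 °C
Reagents that add atoms: none
Why: Buffered fluoride desilylation frees the primary side-chain hydroxyl without touching the acetate, the acrylate or the enol lactone.

**Compound list**

1 | furan-3,4-diyldimethanol | OCc1cocc1CO | starting material
2 | [4-({[tert-butyl(dimethyl)silyl]oxy}methyl)furan-3-yl]methanol | OCc1cocc1CO[Si](C)(C)C(C)(C)C | intermediate
3 | 4-({[tert-butyl(dimethyl)silyl]oxy}methyl)furan-3-carbaldehyde | O=Cc1cocc1CO[Si](C)(C)C(C)(C)C | intermediate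
4 | lithium (E)-1-[4-(TBS-oxymethyl)furan-3-yl]but-2-en-1-olate, racemic | C/C=C/C(O[Li])c1cocc1CO[Si](C)(C)C(C)(C)C | intermediate (not isolated)
5 | lithium (E)-1-[2-lithio-4-(TBS-oxymethyl)furan-3-yl]but-2-en-1-olate, racemic | C/C=C/C(O[Li])c1c([Li])occ1CO[Si](C)(C)C(C)(C)C | intermediate (not isolated)
6 | (E)-1-[2-(hydroxymethyl)-4-(TBS-oxymethyl)furan-3-yl]but-2-en-1-ol, racemic at the carbinol (C8) | C/C=C/C(O)c1c(CO)occ1CO[Si](C)(C)C(C)(C)C | intermediate
7 | tert-butyl {3-[(E)-1-hydroxybut-2-en-1-yl]-4-(TBS-oxymethyl)furan-2-yl}methyl carbonate, racemic | C/C=C/C(O)c1c(COC(=O)OC(C)(C)C)occ1CO[Si](C)(C)C(C)(C)C | intermediate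
8 | tert-butyl {3-[(E)-but-2-enoyl]-4-(TBS-oxymethyl)furan-2-yl}methyl carbonate | C/C=C/C(=O)c1c(COC(=O)OC(C)(C)C)occ1CO[Si](C)(C)C(C)(C)C | intermediate
9 | tert-butyl {3-[(3S)-3-methyl-5-(triisopropylsilyl)pent-4-ynoyl]-4-(TBS-oxymethyl)furan-2-yl}methyl carbonate | C[C@@H](CC(=O)c1c(COC(=O)OC(C)(C)C)occ1CO[Si](C)(C)C(C)(C)C)C#C[Si](C(C)C)(C(C)C)C(C)C | intermediate
10 | tert-butyl {4-(hydroxymethyl)-3-[(3S)-3-methylpent-4-ynoyl]furan-2-yl}methyl carbonate | C[C@@H](CC(=O)c1c(COC(=O)OC(C)(C)C)occ1CO)C#C | intermediate
11 | {5-[(tert-butoxycarbonyloxy)methyl]-4-[(3S)-3-methylpent-4-ynoyl]furan-3-yl}methyl acetate | C[C@@H](CC(=O)c1c(COC(=O)OC(C)(C)C)occ1COC(C)=O)C#C | intermediate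
12 | (S)-lactic acid | C[C@H](O)C(=O)O | starting material
13 | triethylsilyl (2S)-2-[(triethylsilyl)oxy]propanoate | C[C@H](O[Si](CC)(CC)CC)C(=O)O[Si](CC)(CC)CC | intermediate
14 | (2S)-2-[(triethylsilyl)oxy]propanoyl chloride | C[C@H](O[Si](CC)(CC)CC)C(Cl)=O | intermediate
15 | {5-[(tert-butoxycarbonyloxy)methyl]-4-[(3S,7S)-3-methyl-6-oxo-7-(triethylsilyloxy)oct-4-ynoyl]furan-3-yl}methyl acetate | C[C@H](O[Si](CC)(CC)CC)C(=O)C#C[C@@H](C)CC(=O)c1c(COC(=O)OC(C)(C)C)occ1COC(C)=O | intermediate
16 | {5-[(tert-butoxycarbonyloxy)methyl]-4-[(3S,7S)-7-hydroxy-3-methyl-6-oxooct-4-ynoyl]furan-3-yl}methyl acetate | C[C@H](O)C(=O)C#C[C@@H](C)CC(=O)c1c(COC(=O)OC(C)(C)C)occ1COC(C)=O | intermediate (not isolated)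
17 | {5-[(tert-butoxycarbonyloxy)methyl]-4-{(3S)-3-[(5S)-5-methyl-4-oxo-4,5-dihydrofuran-2-yl]butanoyl}furan-3-yl}methyl acetate (the furanone CH–CH3 centre is enolisable) | C[C@@H]1OC(=CC1=O)[C@@H](C)CC(=O)c1c(COC(=O)OC(C)(C)C)occ1COC(C)=O | intermediate
18 | nine-membered-ring ketone (4S,10S): furanone C4 carries C15H3 and the C5H2 link to C6 of the furan; C8 is C=O; C13–OAc on the furan | O=C1C[C@H](C)C2=CC(=O)[C@](C)(Cc3occ(COC(C)=O)c31)O2 | intermediate
19 | ring alcohol (4S,8S,10S): 18 with C8 as CH–OH | O[C@H]1C[C@H](C)C2=CC(=O)[C@](C)(Cc3occ(COC(C)=O)c31)O2 | intermediate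
20 | ethyl 2-(hydroxymethyl)prop-2-enoate | C=C(CO)C(=O)OCC | starting material
21 | ethyl 2-({[tert-butyl(dimethyl)silyl]oxy}methyl)prop-2-enoate | C=C(CO[Si](C)(C)C(C)(C)C)C(=O)OCC | intermediate
22 | 2-({[tert-butyl(dimethyl)silyl]oxy}methyl)prop-2-enoic acid | C=C(CO[Si](C)(C)C(C)(C)C)C(=O)O | intermediate
23 | C8 ester of 19 with 22 (4S,8S,10S) | C=C(CO[Si](C)(C)C(C)(C)C)C(=O)O[C@H]1C[C@H](C)C2=CC(=O)[C@](C)(Cc3occ(COC(C)=O)c31)O2 | intermediate
24 | furan 2,5-endoperoxide of 23 (O–O bridge between C6 and C12) | C=C(CO[Si](C)(C)C(C)(C)C)C(=O)O[C@H]1C[C@H](C)C2=CC(=O)[C@](C)(CC34OOC(O3)C(COC(C)=O)=C41)O2 | intermediate (not isolated)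
25 | γ-hydroxybutenolide from 24 (C12=O, C6–OH, either C6 epimer) | C=C(CO[Si](C)(C)C(C)(C)C)C(=O)O[C@H]1C[C@H](C)C2=CC(=O)[C@](C)(CC3(O)OC(=O)C(COC(C)=O)=C31)O2 | intermediate (not isolated)
26 | side-chain O-TBS ether of the target (4S,8S,10S, 5E) | C=C(CO[Si](C)(C)C(C)(C)C)C(=O)O[C@H]1C[C@H](C)C2=CC(=O)[C@](C)(/C=C3/OC(=O)C(COC(C)=O)=C31)O2 | intermediate
27 | CNP0193735.1 (4S,8S,10S, 5E) | C=C(CO)C(=O)O[C@H]1C[C@H](C)C2=CC(=O)[C@](C)(/C=C3/OC(=O)C(COC(C)=O)=C31)O2 | target

**Step count and risks**

Total steps: 19. Longest linear sequence: 15 (steps 1–8, 11–14, 17–19).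

Steps most likely to fail:

1. Step 13 (proposed new method). O-alkylation or intermolecular coupling may outrun the strained nine-membered C–C closure, and the ligand may not override the substrate's facial bias at C4. Fallback with known chemistry, from 17 back to 18: the carbonate of 17 is cleaved with TFA (CH2Cl2, 0 °C) to the furfuryl alcohol F1, which MnO2 oxidises to the furan-2-carbaldehyde F2. Under high dilution, LiHMDS (1.0 equiv, THF, –78 °C) forms the furanone enolate, which adds to the C5 aldehyde in a reversible intramolecular aldol reaction (the usual C2 aldol reactivity of 3(2H)-furanones) to give the ring carbinol F3; its C5 configuration does not matter. F3 is converted with phenyl chlorothionoformate/DMAP into the thionocarbonate F4, and Barton–McCombie deoxygenation (Bu3SnH, AIBN, benzene, 80 °C) returns 18.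

2. Step 14. Hydride may be delivered from the periphery of the ring against the catalyst's preference, giving the C8 epimer, or the furanone carbonyl may be reduced as well. Fallback, from 18 back to 23: reduction under substrate control (NaBH4, MeOH/CH2Cl2, –40 °C) is accepted to give the (8R)-alcohol F5, and a Mitsunobu esterification with 22 (PPh3, DIAD, THF) inverts C8 and gives 23 directly, bypassing 19.

3. Step 3. Lithiation may occur at the other α-position (C12), followed by O-to-C silyl migration, or the alkoxide may not direct the metalation cleanly in one pot. Fallback, from 3 back to 6: the aldehyde is first masked in situ as its α-amino alkoxide with lithium N,N,N′-trimethylethylenediamide, which directs n-BuLi to C6. Paraformaldehyde and aqueous work-up then give the hydroxymethyl aldehyde F6, and (E)-prop-1-enyllithium (2.2 equiv, –78 °C) adds to F6 to give 6.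

**Further compounds**

F1 | step 13 | {5-(hydroxymethyl)-4-{(3S)-3-[(5S)-5-methyl-4-oxo-4,5-dihydrofuran-2-yl]butanoyl}furan-3-yl}methyl acetate | C[C@@H]1OC(=CC1=O)[C@@H](C)CC(=O)c1c(CO)occ1COC(C)=O
F2 | step 13 | {5-formyl-4-{(3S)-3-[(5S)-5-methyl-4-oxo-4,5-dihydrofuran-2-yl]butanoyl}furan-3-yl}methyl acetate | C[C@@H]1OC(=CC1=O)[C@@H](C)CC(=O)c1c(C=O)occ1COC(C)=O
F3 | step 13 | ring ketone 18 bearing OH on C5 (4S,10S, C5 epimers) | O=C1C[C@H](C)C2=CC(=O)[C@](C)(C(O)c3occ(COC(C)=O)c31)O2
F4 | step 13 | O-phenyl thionocarbonate of F3 | O=C1C[C@H](C)C2=CC(=O)[C@](C)(C(OC(=S)Oc4ccccc4)c3occ(COC(C)=O)c31)O2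
F5 | step 14 | ring alcohol (4S,8R,10S), C8 epimer of 19 | O[C@@H]1C[C@H](C)C2=CC(=O)[C@](C)(Cc3occ(COC(C)=O)c31)O2
F6 | step 3 | 2-(hydroxymethyl)-4-({[tert-butyl(dimethyl)silyl]oxy}methyl)furan-3-carbaldehyde | O=Cc1c(CO)occ1CO[Si](C)(C)C(C)(C)C
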